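The dihydrofuran ring (O1, C2, C3, C3a, C7a) is disconnected at C3–C3a and O1–C2. Both bonds are made in one operation by a formal (3+2) annulation: a ring carbon and the adjacent phenolic oxygen of an acylphloroglucinol act as a C,O-dinucleophile towards an enantiopure 2,3-epoxy-3-methylbutyl electrophile. C-alkylation is followed by strain-releasing 5-exo opening of the oxirane, which sets C2 by inversion and unveils the tertiary carbinol. The step exploits the vicinal C–O bonds at C2 and the carbinol carbon, which are those of a prenyl epoxide. The precursor is the symmetrical 4-O-(1,1-dimethylpropargyl) ether; this ether blocks the para oxygen and later delivers the prenyl group by semihydrogenation and Claisen rearrangement.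

Key step: step 4

Assumption: compounds 1, 2, 5 and 7 and all reagents are taken as commercial.

Remark: the spatial arrangement at the epoxide carbon is the same in 8, 9, 10 and 11. Only the CIP descriptor changes (R in 8, 9 and 11, S in 10), because CH2I outranks the ring carbon of the oxirane.

Step 1
Reactants: 1 benzene-1,3,5-triol (phloroglucinol); 2 3-(4-methoxyphenyl)propanenitrile
Product: 4 1-(2,4,6-trihydroxyphenyl)-3-(4-methoxyphenyl)propan-1-one, via ketiminium chloride 3 (not isolated)
Conditions: HCl (gas), ZnCl2 (cat.), Et2O, 0 °C; then H2O, 100 °C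
Reagents that add atoms: water, O
Why: Houben–Hoesch acylation, in which the nitrilium ion formed from 2 and HCl should attack the very electron-rich ring of 1 once only, because the ketiminium salt 3 deactivates the ring and precipitates, and hot water then hydrolyses it to the ketone.

Step 2
Reactants: 4 1-(2,4,6-trihydroxyphenyl)-3-(4-methoxyphenyl)propan-1-one; 5 3-chloro-3-methylbut-1-yne
Product: 6 1-[2,6-dihydroxy-4-(2-methylbut-3-yn-2-yloxy)phenyl]-3-(4-methoxyphenyl)propan-1-one
Conditions: CuCl2·2H2O (1 mol %), DBU (1.1 equiv), 5 (1.05 equiv), MeCN, 0 °C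
Reagents that add atoms: none
Why: Copper-catalysed O-propargylation of a phenol with a tertiary propargylic chloride should take place at the 4-OH alone, since this is the most acidic hydroxyl and the only one not hydrogen-bonded to the ketone, and only one equivalent of base and of 5 is offered.

Step 3
Reactants: 7 3-methylbut-2-en-1-ol (prenol)
Product: 9 [(2R)-3,3-dimethyloxiran-2-yl]methyl 4-methylbenzenesulfonate, via epoxy alcohol 8 (not isolated)
Conditions: Ti(OiPr)4 (5 mol %), D-(−)-diisopropyl tartrate (6 mol %), cumene hydroperoxide, 4 Å MS, CH2Cl2, −20 °C; then P(OMe)3; then TsCl, Et3N, DMAP (cat.), −10 °C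
Reagents that add atoms: cumene hydroperoxide CC(C)(OO)c1ccccc1; 4-methylbenzenesulfonyl chloride Cc1ccc(cc1)S(Cl)(=O)=O
Why: Sharpless asymmetric epoxidation, in which the titanium catalyst bearing the D-(−)-tartrate ligand delivers oxygen to the alkene face that gives the (2R)-epoxy alcohol 8 (reagent control), followed by in situ tosylation, which spares isolation of the volatile, water-soluble 8 and gives a sulfonate whose enantiomeric purity can be raised by recrystallisation.

Step 4
Reactants: 6 1-[2,6-dihydroxy-4-(2-methylbut-3-yn-2-yloxy)phenyl]-3-(4-methoxyphenyl)propan-1-one; 9 [(2R)-3,3-dimethyloxiran-2-yl]methyl 4-methylbenzenesulfonate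
Product: 12 1-[(2S)-6-hydroxy-2-(2-hydroxypropan-2-yl)-4-(2-methylbut-3-yn-2-yloxy)-2,3-dihydro-1-benzofuran-7-yl]-3-(4-methoxyphenyl)propan-1-one, via epoxy iodide 10 (not isolated), via C-alkylated epoxide 11 (not isolated)
Conditions: K2CO3 (2.5 equiv), NaI (1.2 equiv), 6 in slight excess, CF3CH2OH/H2O (9:1), 25 °C then 50 °C
Reagents that add atoms: none
Why: Proposed new method: the phenoxide of 6 should attack the CH2–I carbon of 10 (formed from 9 by Finkelstein exchange) through its ortho ring carbon to forge the aryl–CH2 bond, and the neighbouring phenoxide of the resulting epoxide 11 should then open the strained oxirane at its CH carbon to forge the O–CH bond and release the tertiary alkoxide as the carbinol. The closest known reaction types are the base-mediated C-alkylation of acylphloroglucinols by alkyl and allyl halides in protic media and the base-mediated cyclisation of ortho-(2,3-epoxy-3-methylbutyl)phenols to 2-(2-hydroxypropan-2-yl)-2,3-dihydrobenzofurans; what is new is their fusion in one flask through an epoxy-alkyl electrophile. The dihydrofuran ring closes in the 5-exo-tet mode by SN2 attack at the secondary epoxide carbon, which basic conditions favour over 6-endo attack at the tertiary carbon. The single new stereocentre is controlled by the (R)-configured epoxide carbon set in step 3, which is untouched in the C–C bond formation and inverted in the ring opening to give (S). The step needs C- over O-alkylation, for which the hydrogen-bonding solvent CF3CH2OH shields the phenoxide oxygens and the soft iodide favours attack by carbon, and it needs closure onto the oxygen ortho to the ketone, which is secured because the para oxygen is blocked as the tertiary propargyl ether while the two free hydroxyls and the two ring C–H positions of 6 are equivalent by symmetry. Attack on the oxirane of 10 instead of on CH2–I is disfavoured by its fully substituted terminus, so no opening and re-closure pathway should scramble the configuration.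

Step 5
Reactants: 12 1-[(2S)-6-hydroxy-2-(2-hydroxypropan-2-yl)-4-(2-methylbut-3-yn-2-yloxy)-2,3-dihydro-1-benzofuran-7-yl]-3-(4-methoxyphenyl)propan-1-one
Product: 13 1-[(2S)-6-hydroxy-2-(2-hydroxypropan-2-yl)-4-(2-methylbut-3-en-2-yloxy)-2,3-dihydro-1-benzofuran-7-yl]-3-(4-methoxyphenyl)propan-1-one
Conditions: H2 (1 atm), Pd/CaCO3 poisoned with Pb(OAc)2, quinoline, EtOAc, 20 °C
Reagents that add atoms: none
Why: Lindlar semihydrogenation, in which the poisoned palladium catalyst should reduce the terminal alkyne to the vinyl group and stop there, leaving the aryl ketone, the aryl ethers and the C2 stereocentre untouched.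

Step 6
Reactants: 13 1-[(2S)-6-hydroxy-2-(2-hydroxypropan-2-yl)-4-(2-methylbut-3-en-2-yloxy)-2,3-dihydro-1-benzofuran-7-yl]-3-(4-methoxyphenyl)propan-1-one
Product: 14 1-[(2S)-4,6-dihydroxy-2-(2-hydroxypropan-2-yl)-5-(3-methylbut-2-en-1-yl)-2,3-dihydro-1-benzofuran-7-yl]-3-(4-methoxyphenyl)propan-1-one (CNP0150199.1)
Conditions: PhNEt2, 130 °C
Reagents that add atoms: none
Why: Aromatic Claisen rearrangement ([3,3]-sigmatropic shift) of the aryl 1,1-dimethylallyl ether, in which the allyl terminus should bond to C5, the only unsubstituted ortho carbon, so that enolisation gives the 3-methylbut-2-enyl side chain and the free 4-OH while the remote C2 stereocentre is not involved.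

Compound list
1 | benzene-1,3,5-triol (phloroglucinol) | Oc1cc(O)cc(O)c1 | starting material
2 | 3-(4-methoxyphenyl)propanenitrile | COc1ccc(CCC#N)cc1 | starting material
3 | 3-(4-methoxyphenyl)-1-(2,4,6-trihydroxyphenyl)propan-1-iminium chloride (ketiminium salt formed in the flask) | COc1ccc(CCC(=[NH2+])c2c(O)cc(O)cc2O)cc1.[Cl-] | intermediate
4 | 1-(2,4,6-trihydroxyphenyl)-3-(4-methoxyphenyl)propan-1-one | COc1ccc(CCC(=O)c2c(O)cc(O)cc2O)cc1 | intermediate
5 | 3-chloro-3-methylbut-1-yne | CC(C)(Cl)C#C | starting material
6 | 1-[2,6-dihydroxy-4-(2-methylbut-3-yn-2-yloxy)phenyl]-3-(4-methoxyphenyl)propan-1-one | COc1ccc(CCC(=O)c2c(O)cc(OC(C)(C)C#C)cc2O)cc1 | intermediate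
7 | 3-methylbut-2-en-1-ol (prenol) | CC(C)=CCO | starting material
8 | [(2R)-3,3-dimethyloxiran-2-yl]methanol (formed in the flask) | CC1(C)O[C@@H]1CO | intermediate
9 | [(2R)-3,3-dimethyloxiran-2-yl]methyl 4-methylbenzenesulfonate | Cc1ccc(cc1)S(=O)(=O)OC[C@H]1OC1(C)C | intermediate
10 | (2S)-2-(iodomethyl)-3,3-dimethyloxirane (formed in the flask) | CC1(C)O[C@@H]1CI | intermediate
11 | 1-[3-{[(2R)-3,3-dimethyloxiran-2-yl]methyl}-2,6-dihydroxy-4-(2-methylbut-3-yn-2-yloxy)phenyl]-3-(4-methoxyphenyl)propan-1-one (formed in the flask) | COc1ccc(CCC(=O)c2c(O)cc(OC(C)(C)C#C)c(C[C@H]3OC3(C)C)c2O)cc1 | intermediate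
12 | 1-[(2S)-6-hydroxy-2-(2-hydroxypropan-2-yl)-4-(2-methylbut-3-yn-2-yloxy)-2,3-dihydro-1-benzofuran-7-yl]-3-(4-methoxyphenyl)propan-1-one | COc1ccc(CCC(=O)c2c(O)cc(OC(C)(C)C#C)c3c2O[C@H](C(C)(C)O)C3)cc1 | intermediate
13 | 1-[(2S)-6-hydroxy-2-(2-hydroxypropan-2-yl)-4-(2-methylbut-3-en-2-yloxy)-2,3-dihydro-1-benzofuran-7-yl]-3-(4-methoxyphenyl)propan-1-one | COc1ccc(CCC(=O)c2c(O)cc(OC(C)(C)C=C)c3c2O[C@H](C(C)(C)O)C3)cc1 | intermediate
14 | 1-[(2S)-4,6-dihydroxy-2-(2-hydroxypropan-2-yl)-5-(3-methylbut-2-en-1-yl)-2,3-dihydro-1-benzofuran-7-yl]-3-(4-methoxyphenyl)propan-1-one (CNP0150199.1) | COc1ccc(CCC(=O)c2c(O)c(CC=C(C)C)c(O)c3c2O[C@H](C(C)(C)O)C3)cc1 | target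

Total step count: 6. Longest linear sequence: 5 steps (steps 1, 2, 4, 5 and 6); step 3 supplies fragment 9 in one step from 7.

Steps most likely to fail

Step 4 (proposed new method). The phenoxide may be alkylated at oxygen instead of at the ring carbon, the product may be alkylated a second time at C5, or the oxirane may open in the 6-endo sense. The fallback uses known chemistry only and makes the two ring bonds in separate steps. It sets out from 6. C-prenylation with 1-bromo-3-methylbut-2-ene in aqueous KOH should give the 3-prenyl ketone F1. Acetylation of both phenols (Ac2O, pyridine) should give the diacetate F2, which protects the electron-rich ring from the oxidant. Shi asymmetric epoxidation of the trisubstituted alkene (D-fructose-derived Shi ketone, KHSO5 as the triple salt 2KHSO5·KHSO4·K2SO4, buffered MeCN/H2O, 0 °C) should, by the spiro transition-state model, give the (R)-epoxide diacetate F3. K2CO3 in MeOH should then remove both acetates to give 11 in the flask, which closes 5-exo with inversion to 12, where the route is rejoined.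

Step 6. The tertiary allyl aryl ether may fragment (loss of the five-carbon unit as isoprene) faster than it rearranges, or the new ortho-prenylphenol may cyclise further onto the 4-OH at the reaction temperature. The fallback replaces the sigmatropic delivery by an intermolecular prenylation and sets out from 13. Allyl transfer to morpholine with Pd(PPh3)4 (zerovalent palladium) in THF at 20 °C should free the phenol and give the dihydrobenzofuran diol F4. C-prenylation of F4 with 1-bromo-3-methylbut-2-ene in aqueous KOH at 0 °C can only take place at C5, the one free ring carbon, and should give 14 directly.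

Step 2. Over-alkylation, C-alkylation of the electron-rich ring, or poor discrimination between the three hydroxyls may erode the yield of the mono-ether. The fallback gives up the latent-prenyl ether for a plain protecting group and sets out from 4. Mitsunobu etherification with benzyl alcohol (PPh3, DIAD, THF, 0 °C) is selective for the most acidic, non-chelated hydroxyl and should give the 4-O-benzyl ether F5. Under the conditions of step 4 with 9, F5 should pass through the C-alkylated benzyl ether epoxide F6 to the benzyl-protected dihydrobenzofuran F7. Hydrogenolysis (H2, 10% Pd/C, EtOAc) should then give the diol F4 already described, and its C-prenylation as above rejoins the route at 14.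

Further compounds
F1 | step 4 | 1-[2,6-dihydroxy-3-(3-methylbut-2-en-1-yl)-4-(2-methylbut-3-yn-2-yloxy)phenyl]-3-(4-methoxyphenyl)propan-1-one | COc1ccc(CCC(=O)c2c(O)cc(OC(C)(C)C#C)c(CC=C(C)C)c2O)cc1
F2 | step 4 | 2-[3-(4-methoxyphenyl)propanoyl]-4-(3-methylbut-2-en-1-yl)-5-(2-methylbut-3-yn-2-yloxy)-1,3-phenylene diacetate | COc1ccc(CCC(=O)c2c(OC(C)=O)cc(OC(C)(C)C#C)c(CC=C(C)C)c2OC(C)=O)cc1
F3 | step 4 | 4-{[(2R)-3,3-dimethyloxiran-2-yl]methyl}-2-[3-(4-methoxyphenyl)propanoyl]-5-(2-methylbut-3-yn-2-yloxy)-1,3-phenylene diacetate | COc1ccc(CCC(=O)c2c(OC(C)=O)cc(OC(C)(C)C#C)c(C[C@H]3OC3(C)C)c2OC(C)=O)cc1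
F4 | step 6 | 1-[(2S)-4,6-dihydroxy-2-(2-hydroxypropan-2-yl)-2,3-dihydro-1-benzofuran-7-yl]-3-(4-methoxyphenyl)propan-1-one | COc1ccc(CCC(=O)c2c(O)cc(O)c3c2O[C@H](C(C)(C)O)C3)cc1
F5 | step 2 | 1-[4-(benzyloxy)-2,6-dihydroxyphenyl]-3-(4-methoxyphenyl)propan-1-one | COc1ccc(CCC(=O)c2c(O)cc(OCc3ccccc3)cc2O)cc1
F6 | step 2 | 1-[4-(benzyloxy)-3-{[(2R)-3,3-dimethyloxiran-2-yl]methyl}-2,6-dihydroxyphenyl]-3-(4-methoxyphenyl)propan-1-one | COc1ccc(CCC(=O)c2c(O)cc(OCc3ccccc3)c(C[C@H]4OC4(C)C)c2O)cc1
F7 | step 2 | 1-[(2S)-4-(benzyloxy)-6-hydroxy-2-(2-hydroxypropan-2-yl)-2,3-dihydro-1-benzofuran-7-yl]-3-(4-methoxyphenyl)propan-1-one | COc1ccc(CCC(=O)c2c(O)cc(OCc3ccccc3)c4c2O[C@H](C(C)(C)O)C4)cc1
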